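**Strategy**

Everything rests on cutting the aryl–C7' bond and the C7–C8 bond in one operation. The key step exploits the environment of C8', which carries C7'H2 (leading to the 4-hydroxy-3,5-dimethoxyphenyl ring), the oxygenated C9'H2 and C8; this pattern maps onto the cyclopropane CH of a 3-oxabicyclo[3.1.0]hexan-2-one derived from (R)-epichlorohydrin. A copper-catalysed aryl Grignard reagent opens the cyclopropane ring at its CH2, and the released lactone–ester enolate is benzylated at C8 by 3,4-dimethoxybenzyl bromide in the same flask. The precursor is the (1S,5R) bicyclic lactone methyl ester; C8' is never touched, and C8 becomes trans once the ester is removed. Reduction, acetylation and debenzylation complete the target.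

Key step: step 5

Remark on the chemistry: read from its SMILES, the target is the (2R,3R)-butane-1,4-diyl diacetate (8R,8'R in lignan numbering). The lactone from (R)-epichlorohydrin is (1S,5R), and the fully specified key-step product is the (3R,4R) ester with trans arylmethyl groups. The aryl Grignard reagent is prepared as a titrated stock solution and counted as a step of its own.

**Route**

Step 1
Reactants: 1 (R)-epichlorohydrin; 2 dimethyl malonate
Product: 6 methyl (1S,5R)-2-oxo-3-oxabicyclo[3.1.0]hexane-1-carboxylate, via chlorohydrin malonate 3 (not isolated), via epoxy malonate 4 (not isolated), via hydroxymethyl cyclopropane diester 5 (not isolated)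
Conditions: NaOMe (1.2 equiv), MeOH, 0 °C to reflux; dilute HCl work-up; distillation
Reagents that add atoms: none
Why: Malonate alkylation–cyclopropanation–lactonisation cascade: the malonate anion opens the epoxide of 1 at its CH2 to give 3, the alkoxide re-closes onto the CH2Cl carbon to give 4, the malonate carbanion opens this new epoxide at the stereocentre by a 3-exo-tet SN2 attack with inversion to give 5, and the hydroxymethyl group lactonises onto the cis ester, so the one stereocentre of 1 fixes both C5 (R) and, through the obligatory cis ring fusion, C1 (S).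

Step 2
Reactants: 7 4-bromo-2,6-dimethoxyphenol
Product: 8 2-(benzyloxy)-5-bromo-1,3-dimethoxybenzene
Conditions: BnBr (1.2 equiv), K2CO3 (2 equiv), DMF, 60 °C
Reagents that add atoms: benzyl bromide, BrCc1ccccc1
Why: Williamson ether synthesis of the phenoxide with a benzylic bromide, which masks the acidic phenol through the organometallic and hydride steps as a group that hydrogenolysis removes at the end without touching acetates.

Step 3
Reactants: 8 2-(benzyloxy)-5-bromo-1,3-dimethoxybenzene
Product: 9 (4-benzyloxy-3,5-dimethoxyphenyl)magnesium bromide (titrated THF solution)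
Conditions: Mg turnings (I2 crystal), THF, 50 °C
Reagents that add atoms: magnesium, [Mg]
Why: Grignard formation by insertion of magnesium into the aryl C–Br bond, routine for alkoxy-substituted bromoarenes in THF, with the aryl methyl and benzyl ethers inert.

Step 4
Reactants: 10 3,4-dimethoxybenzyl alcohol
Product: 11 3,4-dimethoxybenzyl bromide
Conditions: PBr3 (0.4 equiv), CH2Cl2, 0 °C; used at once
Reagents that add atoms: phosphorus tribromide, BrP(Br)Br
Why: PBr3 turns the hydroxyl into a leaving group that bromide displaces at the electron-rich benzylic carbon (alcohol-to-bromide substitution), and the labile bromide is taken on directly.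

Step 5
Reactants: 6 methyl (1S,5R)-2-oxo-3-oxabicyclo[3.1.0]hexane-1-carboxylate; 9 (4-benzyloxy-3,5-dimethoxyphenyl)magnesium bromide; 11 3,4-dimethoxybenzyl bromide
Product: 13 methyl (3R,4R)-4-(4-benzyloxy-3,5-dimethoxybenzyl)-3-(3,4-dimethoxybenzyl)-2-oxotetrahydrofuran-3-carboxylate, via magnesium enolate 12 (not isolated)
Conditions: CuI (10 mol%), THF, 9 (1.1 equiv) added at −30 °C, then to 0 °C; then DMPU, 11 (1.5 equiv), n-Bu4NI (10 mol%), 0 to 40 °C; aq. NH4Cl
Reagents that add atoms: none
Why: Transmetalation of 9 to CuI gives an arylcopper species that attacks the unsubstituted cyclopropane CH2 (C6) of 6 in an SN2-type homoconjugate addition, the C1–C6 bond breaking with the lactone–ester-stabilised carbanion as leaving group to give magnesium enolate 12, which is then C-alkylated by 11 once DMPU loosens the magnesium chelate. The closest known reaction types are the copper-catalysed Grignard opening of 2-oxo-3-oxabicyclo[3.1.0]hexane-1-carboxylates and the benzylation of 2-oxotetrahydrofuran-3-carboxylate (malonate-type) enolates, run here as one addition–enolate-trapping sequence. No ring is closed, since the cyclopropane ring is opened and the lactone ring is kept. No bond to the epichlorohydrin-derived CH is broken, so it becomes C4 (R) of 13 with its configuration intact, and the new quaternary C3 (R) is set by substrate control because the benzylic bromide meets the planar enolate on the face anti to the C4 arylmethyl group. The step needs attack at the cyclopropane CH2 and not at the ester carbonyl, the lactone carbonyl or the ring CH, which the soft organocopper nucleophile at low temperature, the double activation of the ring and the unhindered methylene should secure, while C- over O-alkylation follows from the soft benzylic electrophile. Any minor C3 epimer is harmless because C3 is re-set in step 6.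

Step 6
Reactants: 13 methyl (3R,4R)-4-(4-benzyloxy-3,5-dimethoxybenzyl)-3-(3,4-dimethoxybenzyl)-2-oxotetrahydrofuran-3-carboxylate
Product: 14 (3R,4R)-4-(4-benzyloxy-3,5-dimethoxybenzyl)-3-(3,4-dimethoxybenzyl)dihydrofuran-2(3H)-one
Conditions: LiCl (3 equiv), H2O (2 equiv), DMSO, 140 °C; then DBU, toluene, 100 °C if any cis isomer remains
Reagents that add atoms: none
Why: Krapcho demethoxycarbonylation (chloride SN2 attack at the ester methyl, loss of CO2 and reprotonation at C3) removes the temporary ester, and C3, being epimerisable under the hot, mildly basic conditions, should settle in the thermodynamically favoured 3,4-trans arrangement (3R,4R) while C4 is untouched.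

Step 7
Reactants: 14 (3R,4R)-4-(4-benzyloxy-3,5-dimethoxybenzyl)-3-(3,4-dimethoxybenzyl)dihydrofuran-2(3H)-one
Product: 15 (2R,3R)-2-(3,4-dimethoxybenzyl)-3-(4-benzyloxy-3,5-dimethoxybenzyl)butane-1,4-diol
Conditions: LiAlH4 (1.5 equiv), THF, 0 °C to rt; then H2O, 15% aq. NaOH, H2O
Reagents that add atoms: none
Why: Hydride reduction of the lactone to the 1,4-diol, in which the ethers are inert and hydride addition to the carbonyl is much faster than enolisation at C3, so both stereocentres are carried through unchanged.

Step 8
Reactants: 15 (2R,3R)-2-(3,4-dimethoxybenzyl)-3-(4-benzyloxy-3,5-dimethoxybenzyl)butane-1,4-diol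
Product: 16 (2R,3R)-2-(3,4-dimethoxybenzyl)-3-(4-benzyloxy-3,5-dimethoxybenzyl)butane-1,4-diyl diacetate
Conditions: Ac2O (3 equiv), pyridine, DMAP (5 mol%), CH2Cl2, rt
Reagents that add atoms: acetic anhydride, CC(=O)OC(C)=O
Why: DMAP-catalysed acylation of the two primary alcohols, which are the only acylable groups because the phenol is still a benzyl ether.

Step 9
Reactants: 16 (2R,3R)-2-(3,4-dimethoxybenzyl)-3-(4-benzyloxy-3,5-dimethoxybenzyl)butane-1,4-diyl diacetate
Product: 17 Justin C, (2R,3R)-2-(3,4-dimethoxybenzyl)-3-(4-hydroxy-3,5-dimethoxybenzyl)butane-1,4-diyl diacetate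
Conditions: H2 (1 atm), 10% Pd/C, EtOAc, rt
Reagents that add atoms: none
Why: Catalytic hydrogenolysis of the benzyl aryl ether over palladium frees the phenol, while acetates, aryl methyl ethers and the arylmethyl C–C bonds are stable in a non-nucleophilic solvent and no stereocentre is involved.

**Compound list**

1 | (R)-epichlorohydrin, (2R)-2-(chloromethyl)oxirane | ClC[C@H]1CO1 | starting material
2 | dimethyl malonate | COC(=O)CC(=O)OC | starting material
3 | dimethyl 2-[(2R)-3-chloro-2-hydroxypropyl]propanedioate | COC(=O)C(C(=O)OC)C[C@@H](O)CCl | intermediate (not isolated)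
4 | dimethyl 2-{[(2R)-oxiran-2-yl]methyl}propanedioate | COC(=O)C(C(=O)OC)C[C@@H]1CO1 | intermediate (not isolated)
5 | dimethyl (2R)-2-(hydroxymethyl)cyclopropane-1,1-dicarboxylate | COC(=O)C1(C(=O)OC)C[C@H]1CO | intermediate (not isolated)
6 | methyl (1S,5R)-2-oxo-3-oxabicyclo[3.1.0]hexane-1-carboxylate | COC(=O)[C@@]1(C2=O)[C@H](CO2)C1 | intermediate
7 | 4-bromo-2,6-dimethoxyphenol | COc1cc(Br)cc(OC)c1O | starting material
8 | 2-(benzyloxy)-5-bromo-1,3-dimethoxybenzene | COc1cc(Br)cc(OC)c1OCc1ccccc1 | intermediate
9 | (4-benzyloxy-3,5-dimethoxyphenyl)magnesium bromide | COc1cc([Mg]Br)cc(OC)c1OCc1ccccc1 | intermediate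
10 | 3,4-dimethoxybenzyl alcohol | COc1ccc(CO)cc1OC | starting material
11 | 3,4-dimethoxybenzyl bromide | COc1ccc(CBr)cc1OC | intermediate
12 | bromomagnesium enolate of methyl (4R)-4-(4-benzyloxy-3,5-dimethoxybenzyl)-2-oxotetrahydrofuran-3-carboxylate | COC(O[Mg]Br)=C1C(=O)OC[C@@H]1Cc1cc(OC)c(OCc2ccccc2)c(OC)c1 | intermediate (not isolated)
13 | methyl (3R,4R)-4-(4-benzyloxy-3,5-dimethoxybenzyl)-3-(3,4-dimethoxybenzyl)-2-oxotetrahydrofuran-3-carboxylate | COc1ccc(C[C@@](C(=O)OC)(C2=O)[C@H](CO2)Cc2cc(OC)c(OCc3ccccc3)c(OC)c2)cc1OC | intermediate
14 | (3R,4R)-4-(4-benzyloxy-3,5-dimethoxybenzyl)-3-(3,4-dimethoxybenzyl)dihydrofuran-2(3H)-one | COc1ccc(C[C@@H](C2=O)[C@H](CO2)Cc2cc(OC)c(OCc3ccccc3)c(OC)c2)cc1OC | intermediate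
15 | (2R,3R)-2-(3,4-dimethoxybenzyl)-3-(4-benzyloxy-3,5-dimethoxybenzyl)butane-1,4-diol | COc1ccc(C[C@@H](CO)[C@H](CO)Cc2cc(OC)c(OCc3ccccc3)c(OC)c2)cc1OC | intermediate
16 | (2R,3R)-2-(3,4-dimethoxybenzyl)-3-(4-benzyloxy-3,5-dimethoxybenzyl)butane-1,4-diyl diacetate | COc1ccc(C[C@@H](COC(C)=O)[C@H](COC(C)=O)Cc2cc(OC)c(OCc3ccccc3)c(OC)c2)cc1OC | intermediate
17 | Justin C, (2R,3R)-2-(3,4-dimethoxybenzyl)-3-(4-hydroxy-3,5-dimethoxybenzyl)butane-1,4-diyl diacetate | COc1ccc(C[C@@H](COC(C)=O)[C@H](COC(C)=O)Cc2cc(OC)c(O)c(OC)c2)cc1OC | target

**Step count and risks**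

Total step count: 9. Longest linear sequence: 7 steps (steps 2, 3, 5, 6, 7, 8 and 9, from 7 to 17).

Most likely to fail, in order of risk:

Step 5. The chelated magnesium enolate may be alkylated only sluggishly. Residual arylmetal may consume the benzylic bromide by cross-coupling, or add to a carbonyl group in competition with cyclopropane opening. The fallback separates the two bond formations and alkylates a simple lactone enolate instead. Setting out from 6 and 9, the ring opening alone is run with CuI in THF at −30 to 0 °C and quenched with 1 M HCl. This should give methyl (4R)-4-(4-benzyloxy-3,5-dimethoxybenzyl)-2-oxotetrahydrofuran-3-carboxylate F1 as a mixture of C3 epimers. Krapcho demethoxycarbonylation (LiCl, H2O, DMSO, 140 °C) then gives (4R)-4-(4-benzyloxy-3,5-dimethoxybenzyl)dihydrofuran-2(3H)-one F2. Its lithium enolate (LiN(SiMe3)2, THF, −78 °C) is alkylated by 11 on the face anti to the C4 substituent, which is the standard trans-selective route to dibenzylbutyrolactones. The fallback comes back to the route at 14.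

Step 6. At 140 °C chloride or hydroxide may open the lactone, aryl methyl ethers may be slowly cleaved, and equilibration of C3 to trans may stay incomplete. The fallback replaces nucleophilic demethylation by hydrolysis and thermal decarboxylation. Setting out from 13, LiOH in THF/H2O at rt saponifies the ester and reversibly opens the lactone, and acidification with HCl re-closes the ring. This should give (4R)-4-(4-benzyloxy-3,5-dimethoxybenzyl)-3-(3,4-dimethoxybenzyl)-2-oxotetrahydrofuran-3-carboxylic acid F3, whose C3 configuration is immaterial. Heating F3 in xylene at 140 °C expels CO2, and brief base equilibration (DBU, hot toluene) should leave the trans lactone. The fallback comes back to the route at 14.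

Step 1. Part of the malonate may displace chloride directly instead of opening the epoxide first, which leads to the enantiomeric lactone and erodes enantiomeric purity; oligomerisation may also lower the yield. Enantiomeric purity is to be checked at 14 and raised by crystallisation if needed. The fallback uses a cyclic sulfate, in which the secondary C–O bond is displaced exactly once with inversion whichever carbon is attacked first, so no such leak is possible. Setting out from 2, with commercially available (2R)-3-(benzyloxy)propane-1,2-diol F4 in place of 1, SOCl2 and Et3N in CH2Cl2 at 0 °C give (4S)-4-[(benzyloxy)methyl]-1,3,2-dioxathiolane 2-oxide F5 (both sulfur epimers). Oxidation with NaIO4 and catalytic RuCl3 in MeCN/H2O gives (4S)-4-[(benzyloxy)methyl]-1,3,2-dioxathiolane 2,2-dioxide F6. Double alkylation of 2 with F6 (NaH 2 equiv, DME, reflux) gives dimethyl (2R)-2-[(benzyloxy)methyl]cyclopropane-1,1-dicarboxylate F7. Hydrogenolysis (H2, Pd/C, MeOH) then gives 5, where the fallback comes back to the route, and 5 lactonises with catalytic TsOH in warm toluene to 6.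

Further compounds
F1 | step 5 | methyl (4R)-4-(4-benzyloxy-3,5-dimethoxybenzyl)-2-oxotetrahydrofuran-3-carboxylate (C3 epimers) | COC(=O)C1C(=O)OC[C@@H]1Cc1cc(OC)c(OCc2ccccc2)c(OC)c1
F2 | step 5 | (4R)-4-(4-benzyloxy-3,5-dimethoxybenzyl)dihydrofuran-2(3H)-one | O=C1C[C@@H](Cc2cc(OC)c(OCc3ccccc3)c(OC)c2)CO1
F3 | step 6 | (4R)-4-(4-benzyloxy-3,5-dimethoxybenzyl)-3-(3,4-dimethoxybenzyl)-2-oxotetrahydrofuran-3-carboxylic acid (C3 epimers) | COc1ccc(CC2(C(=O)O)C(=O)OC[C@@H]2Cc3cc(OC)c(OCc4ccccc4)c(OC)c3)cc1OC
F4 | step 1 | (2R)-3-(benzyloxy)propane-1,2-diol | OC[C@@H](O)COCc1ccccc1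
F5 | step 1 | (4S)-4-[(benzyloxy)methyl]-1,3,2-dioxathiolane 2-oxide | O=S1OC[C@H](COCc2ccccc2)O1
F6 | step 1 | (4S)-4-[(benzyloxy)methyl]-1,3,2-dioxathiolane 2,2-dioxide | O=S1(=O)OC[C@H](COCc2ccccc2)O1
F7 | step 1 | dimethyl (2R)-2-[(benzyloxy)methyl]cyclopropane-1,1-dicarboxylate | COC(=O)C1(C(=O)OC)C[C@H]1COCc1ccccc1
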